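**Retrosynthetic overview**
1. The target comes from the 8‑hydroxy α‑methylene lactone 25 by acylation at O8 with the (S)‑Roche‑acid silyl ether 28, then global desilylation.
2. The exocyclic methylene is put on the saturated macrocyclic lactone 20 by a Mannich reaction and elimination; the ten‑membered carbocycle (second ring) is closed by ring‑closing metathesis at C1=C10.
3. The C8–C9 bond and the C8 carbinol come from a catalyst‑controlled methallylation of lactone aldehyde 17.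
4. The key C6–C7 bond is an intermolecular Evans syn‑aldol of succinate imide 11 with the (Z)‑enal 8; the adduct lactonises, so the γ‑lactone is the first ring formed.
5. Enal 8 comes from prop‑2‑yn‑1‑ol by syn‑carbocupration of ynoate 4, which fixes the C4=C5 geometry.

Assumption: the SMILES is taken literally (C1=C10 Z, i.e. ring‑cis with the methyl trans to C2; C4=C5 ring‑trans; 6R,7R,8S and 2′S); germacrane numbering is used for positions. TBDPS = SiPh2tBu, TES = SiEt3, TBS = SiMe2tBu. The route is a plan and has not been run.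

**Step 1**
Reactants: 1 prop-2-yn-1-ol
Product: 2 tert-butyl(diphenyl)(prop-2-yn-1-yloxy)silane
Conditions: TBDPSCl, imidazole, CH2Cl2, 0 °C → rt
Reagents that add atoms: tert-butyl(chloro)diphenylsilane, CC(C)(C)[Si](Cl)(c1ccccc1)c1ccccc1
Why: Silylation of the primary alcohol gives an ether that survives every step up to the final fluoride deprotection.

**Step 2**
Reactants: 2 tert-butyl(diphenyl)(prop-2-yn-1-yloxy)silane
Product: 4 ethyl 4-(TBDPSO)but-2-ynoate, via lithium acetylide 3 (not isolated)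
Conditions: n-BuLi, THF, −78 °C; then ClCO2Et, −78 → 0 °C
Reagents that add atoms: ethyl chloroformate, CCOC(=O)Cl
Why: Deprotonation of the terminal alkyne and C‑acylation of the acetylide with the chloroformate gives the ynoate (future C6).

**Step 3**
Reactants: 4 ethyl 4-(TBDPSO)but-2-ynoate
Product: 6 ethyl (2Z)-3-(TBDPSOCH2)hepta-2,6-dienoate, via alkenylcopper 5 (not isolated)
Conditions: CH2=CHCH2CH2MgBr, CuBr·SMe2, THF, −78 °C; then 4, −78 °C; NH4Cl (aq), −78 °C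
Reagents that add atoms: but-3-en-1-ylmagnesium bromide, C=CCC[Mg]Br
Why: Syn‑carbocupration of the ynoate followed by cold protonation puts the butenyl chain trans and the CH2OTBDPS arm cis to the ester, which is the C4=C5 geometry of the target.

**Step 4**
Reactants: 6 ethyl (2Z)-3-(TBDPSOCH2)hepta-2,6-dienoate
Product: 7 (2Z)-3-(TBDPSOCH2)hepta-2,6-dien-1-ol
Conditions: iBu2AlH, CH2Cl2, −78 °C
Reagents that add atoms: none
Why: Hydride 1,2‑reduction of the enoate gives the allylic alcohol without touching the olefin geometry.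

**Step 5**
Reactants: 7 (2Z)-3-(TBDPSOCH2)hepta-2,6-dien-1-ol
Product: 8 (2Z)-3-(TBDPSOCH2)hepta-2,6-dienal
Conditions: MnO2, CH2Cl2, rt; used at once
Reagents that add atoms: none
Why: Neutral allylic oxidation gives the enal without E/Z isomerisation.

**Step 6**
Reactants: 9 (4S)-4-benzyl-1,3-oxazolidin-2-one; 10 methyl 4-chloro-4-oxobutanoate
Product: 11 methyl 4-[(4S)-4-benzyl-2-oxo-1,3-oxazolidin-3-yl]-4-oxobutanoate
Conditions: Et3N, DMAP (cat.), CH2Cl2, 0 °C → rt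
Reagents that add atoms: none
Why: N‑Acylation of the auxiliary gives the succinate imide that carries C7, C8, C11 and C12.

**Step 7**
Reactants: 11 methyl 4-[(4S)-4-benzyl-2-oxo-1,3-oxazolidin-3-yl]-4-oxobutanoate; 8 (2Z)-3-(TBDPSOCH2)hepta-2,6-dienal
Product: 14 (4S)-4-benzyl-3-{[(2R,3S)-2-[(1Z)-2-(TBDPSOCH2)hexa-1,5-dien-1-yl]-5-oxooxolan-3-yl]carbonyl}-1,3-oxazolidin-2-one, via boron enolate 12 (not isolated), via syn-aldol adduct 13 (not isolated)
Conditions: Bu2BOTf, iPr2NEt, CH2Cl2, 0 °C; then 8, −78 → 0 °C; pH 7 buffer (NaH2PO4/Na2HPO4), MeOH, H2O2, 0 °C; lactonisation completed on silica gel, CH2Cl2, rt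
Reagents that add atoms: none
Why: Evans syn‑aldol reaction: the (Z)‑boron enolate adds through a Zimmerman–Traxler chair on the face away from the benzyl group, setting C6 and C7, and the aldolate closes onto the methyl ester to give the trans γ‑lactone.

**Step 8**
Reactants: 14 (4S)-4-benzyl-3-{[(2R,3S)-2-[(1Z)-2-(TBDPSOCH2)hexa-1,5-dien-1-yl]-5-oxooxolan-3-yl]carbonyl}-1,3-oxazolidin-2-one
Product: 15 (2R,3S)-2-[(1Z)-2-(TBDPSOCH2)hexa-1,5-dien-1-yl]-5-oxooxolane-3-carboxylic acid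
Conditions: LiOH, H2O2, THF/H2O, 0 °C; Na2SO3; HCl (aq) to pH 2–3
Reagents that add atoms: hydrogen peroxide, OO, used with lithium hydroxide, [Li+].[OH-], as LiOOH
Why: Hydroperoxide hydrolysis cleaves the imide at the exocyclic carbonyl, and any opened lactone re‑closes on acidification because O6 is the only hydroxyl present.

**Step 9**
Reactants: 15 (2R,3S)-2-[(1Z)-2-(TBDPSOCH2)hexa-1,5-dien-1-yl]-5-oxooxolane-3-carboxylic acid
Product: 17 (2R,3S)-2-[(1Z)-2-(TBDPSOCH2)hexa-1,5-dien-1-yl]-5-oxooxolane-3-carbaldehyde, via acid chloride 16 (not isolated)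
Conditions: (COCl)2, DMF (cat.), CH2Cl2, 0 °C → rt; evaporate; then Bu3SnH, Pd(PPh3)4 (5 mol%), toluene, rt
Reagents that add atoms: none
Why: Pd‑catalysed tin hydride reduction of the acid chloride gives the aldehyde under neutral conditions, avoiding a hydroxymethyl lactone (which could translactonise) and borane (which would hydroborate the terminal olefin).

**Step 10**
Reactants: 17 (2R,3S)-2-[(1Z)-2-(TBDPSOCH2)hexa-1,5-dien-1-yl]-5-oxooxolane-3-carbaldehyde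
Product: 18 (4R,5R)-5-[(1Z)-2-(TBDPSOCH2)hexa-1,5-dien-1-yl]-4-[(1S)-1-hydroxy-3-methylbut-3-en-1-yl]oxolan-2-one
Conditions: (S)-BINOL (20 mol%), Ti(OiPr)4 (10 mol%), 4 Å MS, CH2Cl2; tributyl(2-methylallyl)stannane, −20 °C, 60 h; NaHCO3 (aq)
Reagents that add atoms: tributyl(2-methylallyl)stannane, C=C(C)C[Sn](CCCC)(CCCC)CCCC
Why: Keck catalytic asymmetric carbonyl methallylation: the (S)‑BINOL–titanium catalyst directs attack to the Si face of the aldehyde and so sets 8S under neutral conditions that neither epimerise C7 nor open the lactone.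

**Step 11**
Reactants: 18 (4R,5R)-5-[(1Z)-2-(TBDPSOCH2)hexa-1,5-dien-1-yl]-4-[(1S)-1-hydroxy-3-methylbut-3-en-1-yl]oxolan-2-one
Product: 19 (4S,5R)-5-[(1Z)-2-(TBDPSOCH2)hexa-1,5-dien-1-yl]-4-[(1S)-3-methyl-1-(TESO)but-3-en-1-yl]oxolan-2-one
Conditions: TESOTf, 2,6-lutidine, CH2Cl2, −78 °C
Reagents that add atoms: triethylsilyl trifluoromethanesulfonate, CC[Si](CC)(CC)OS(=O)(=O)C(F)(F)F
Why: Fast low‑temperature silylation caps O8 before it can translactonise and protects it for the enolate chemistry.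

**Step 12**
Reactants: 19 (4S,5R)-5-[(1Z)-2-(TBDPSOCH2)hexa-1,5-dien-1-yl]-4-[(1S)-3-methyl-1-(TESO)but-3-en-1-yl]oxolan-2-one
Product: 20 (3aS,4S,6Z,10Z,11aR)-10-(TBDPSOCH2)-6-methyl-4-(TESO)-3a,4,5,8,9,11a-hexahydrocyclodeca[b]furan-2(3H)-one
Conditions: second-generation Grubbs catalyst RuCl2(=CHPh)(PCy3)(H2IMes) (15 mol%, in portions), toluene (1 mM), 80 °C
Reagents that add atoms: none
Why: Ring‑closing metathesis of the terminal and 1,1‑disubstituted olefins closes the ten‑membered ring; the Z olefin is expected because a cis,trans‑cyclodeca‑1,5‑diene is the least strained arrangement next to the existing ring‑trans C4=C5 bond.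

**Step 13**
Reactants: 20 (3aS,4S,6Z,10Z,11aR)-10-(TBDPSOCH2)-6-methyl-4-(TESO)-3a,4,5,8,9,11a-hexahydrocyclodeca[b]furan-2(3H)-one
Product: 22 (3aS,4S,6Z,10Z,11aR)-10-(TBDPSOCH2)-3-[(dimethylamino)methyl]-6-methyl-4-(TESO)-3a,4,5,8,9,11a-hexahydrocyclodeca[b]furan-2(3H)-one (C3 epimers), via lithium enolate 21 (not isolated)
Conditions: LiN(iPr)2, THF, −78 °C; then CH2=NMe2+ I−, −78 °C → rt
Reagents that add atoms: N,N-dimethylmethyleneiminium iodide (Eschenmoser's salt), C=[N+](C)C.[I-]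
Why: Mannich reaction of the lactone enolate introduces C13; the new C11 centre is irrelevant because it becomes sp2 in the next step.

**Step 14**
Reactants: 22 (3aS,4S,6Z,10Z,11aR)-10-(TBDPSOCH2)-3-[(dimethylamino)methyl]-6-methyl-4-(TESO)-3a,4,5,8,9,11a-hexahydrocyclodeca[b]furan-2(3H)-one
Product: 24 (3aS,4S,6Z,10Z,11aR)-10-(TBDPSOCH2)-6-methyl-3-methylidene-4-(TESO)-3a,4,5,8,9,11a-hexahydrocyclodeca[b]furan-2(3H)-one, via ammonium iodide 23 (not isolated)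
Conditions: MeI, MeOH/CH2Cl2, rt; then NaHCO3 (aq), CH2Cl2, rt
Reagents that add atoms: none
Why: Exhaustive N‑methylation followed by mild base elimination (E1cB, Hofmann type) gives the α‑methylene lactone.

**Step 15**
Reactants: 24 (3aS,4S,6Z,10Z,11aR)-10-(TBDPSOCH2)-6-methyl-3-methylidene-4-(TESO)-3a,4,5,8,9,11a-hexahydrocyclodeca[b]furan-2(3H)-one
Product: 25 (3aR,4S,6Z,10Z,11aR)-10-(TBDPSOCH2)-4-hydroxy-6-methyl-3-methylidene-3a,4,5,8,9,11a-hexahydrocyclodeca[b]furan-2(3H)-one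
Conditions: PPTS (cat.), MeOH/CH2Cl2, 0 °C → rt
Reagents that add atoms: none
Why: Acid‑catalysed methanolysis removes the secondary TES ether selectively while the primary TBDPS ether stays, and the absence of base avoids lactone migration.

**Step 16**
Reactants: 26 methyl (2S)-3-hydroxy-2-methylpropanoate
Product: 27 methyl (2S)-3-(TBSO)-2-methylpropanoate
Conditions: TBSCl, imidazole, CH2Cl2, rt
Reagents that add atoms: tert-butyl(chloro)dimethylsilane, CC(C)(C)[Si](C)(C)Cl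
Why: Silylation protects the side‑chain hydroxyl of the (S)‑Roche ester, whose stereocentre becomes C2′ of the target.

**Step 17**
Reactants: 27 methyl (2S)-3-(TBSO)-2-methylpropanoate
Product: 28 (2S)-3-(TBSO)-2-methylpropanoic acid
Conditions: LiOH, THF/MeOH/H2O, 0 °C; HCl (aq) to pH 3
Reagents that add atoms: lithium hydroxide, [Li+].[OH-]
Why: Cold saponification gives the acid without epimerising the α‑centre.

**Step 18**
Reactants: 25 (3aR,4S,6Z,10Z,11aR)-10-(TBDPSOCH2)-4-hydroxy-6-methyl-3-methylidene-3a,4,5,8,9,11a-hexahydrocyclodeca[b]furan-2(3H)-one; 28 (2S)-3-(TBSO)-2-methylpropanoic acid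
Product: 29 (3aR,4S,6Z,10Z,11aR)-10-(TBDPSOCH2)-6-methyl-3-methylidene-2-oxo-2,3,3a,4,5,8,9,11a-octahydrocyclodeca[b]furan-4-yl (2S)-3-(TBSO)-2-methylpropanoate
Conditions: DCC, DMAP (cat.), CH2Cl2, 0 °C → rt
Reagents that add atoms: none
Why: Steglich esterification acylates the 8‑hydroxyl with retention at C8 and C2′.

**Step 19**
Reactants: 29 (3aR,4S,6Z,10Z,11aR)-10-(TBDPSOCH2)-6-methyl-3-methylidene-2-oxo-2,3,3a,4,5,8,9,11a-octahydrocyclodeca[b]furan-4-yl (2S)-3-(TBSO)-2-methylpropanoate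
Product: 30 (3aR,4S,6Z,10Z,11aR)-10-(hydroxymethyl)-6-methyl-3-methylidene-2-oxo-2,3,3a,4,5,8,9,11a-octahydrocyclodeca[b]furan-4-yl (2S)-3-hydroxy-2-methylpropanoate
Conditions: HF·pyridine, pyridine, THF, 0 °C → rt
Reagents that add atoms: none
Why: Buffered fluoride desilylation removes both silyl ethers without harming the ester, the α‑methylene lactone or the 1,5‑diene.

**Compound list**
1 | prop-2-yn-1-ol | C#CCO | starting material
2 | tert-butyl(diphenyl)(prop-2-yn-1-yloxy)silane | C#CCO[Si](c1ccccc1)(c1ccccc1)C(C)(C)C | intermediate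
3 | lithium acetylide of 2 | [Li]C#CCO[Si](c1ccccc1)(c1ccccc1)C(C)(C)C | intermediate
4 | ethyl 4-(TBDPSO)but-2-ynoate | CCOC(=O)C#CCO[Si](c1ccccc1)(c1ccccc1)C(C)(C)C | intermediate
5 | alkenylcopper adduct of 4 (Cu on C2, cis to the butenyl group on C3) | CCOC(=O)/C([Cu])=C(\CO[Si](c1ccccc1)(c1ccccc1)C(C)(C)C)CCC=C | intermediate
6 | ethyl (2Z)-3-(TBDPSOCH2)hepta-2,6-dienoate | CCOC(=O)/C=C(\CO[Si](c1ccccc1)(c1ccccc1)C(C)(C)C)CCC=C | intermediate
7 | (2Z)-3-(TBDPSOCH2)hepta-2,6-dien-1-ol | OC/C=C(\CO[Si](c1ccccc1)(c1ccccc1)C(C)(C)C)CCC=C | intermediate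
8 | (2Z)-3-(TBDPSOCH2)hepta-2,6-dienal | O=C/C=C(\CO[Si](c1ccccc1)(c1ccccc1)C(C)(C)C)CCC=C | intermediate
9 | (4S)-4-benzyl-1,3-oxazolidin-2-one | O=C1N[C@@H](Cc2ccccc2)CO1 | starting material
10 | methyl 4-chloro-4-oxobutanoate | COC(=O)CCC(Cl)=O | starting material
11 | methyl 4-[(4S)-4-benzyl-2-oxo-1,3-oxazolidin-3-yl]-4-oxobutanoate | COC(=O)CCC(=O)N1[C@@H](Cc2ccccc2)COC1=O | intermediate
12 | dibutylboron (Z)-enolate of 11 | COC(=O)C/C=C(\OB(CCCC)CCCC)N1[C@@H](Cc2ccccc2)COC1=O | intermediate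
13 | methyl (3S,4R,5Z)-3-{[(4S)-4-benzyl-2-oxo-1,3-oxazolidin-3-yl]carbonyl}-6-(TBDPSOCH2)-4-hydroxydeca-5,9-dienoate | COC(=O)C[C@H](C(=O)N1[C@@H](Cc2ccccc2)COC1=O)[C@H](O)/C=C(\CO[Si](c3ccccc3)(c3ccccc3)C(C)(C)C)CCC=C | intermediate
14 | (4S)-4-benzyl-3-{[(2R,3S)-2-[(1Z)-2-(TBDPSOCH2)hexa-1,5-dien-1-yl]-5-oxooxolan-3-yl]carbonyl}-1,3-oxazolidin-2-one | O=C1C[C@H](C(=O)N2[C@@H](Cc3ccccc3)COC2=O)[C@@H](/C=C(\CO[Si](c4ccccc4)(c4ccccc4)C(C)(C)C)CCC=C)O1 | intermediate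
15 | (2R,3S)-2-[(1Z)-2-(TBDPSOCH2)hexa-1,5-dien-1-yl]-5-oxooxolane-3-carboxylic acid | O=C1C[C@H](C(=O)O)[C@@H](/C=C(\CO[Si](c2ccccc2)(c2ccccc2)C(C)(C)C)CCC=C)O1 | intermediate
16 | (2R,3S)-2-[(1Z)-2-(TBDPSOCH2)hexa-1,5-dien-1-yl]-5-oxooxolane-3-carbonyl chloride | O=C1C[C@H](C(Cl)=O)[C@@H](/C=C(\CO[Si](c2ccccc2)(c2ccccc2)C(C)(C)C)CCC=C)O1 | intermediate
17 | (2R,3S)-2-[(1Z)-2-(TBDPSOCH2)hexa-1,5-dien-1-yl]-5-oxooxolane-3-carbaldehyde | O=C1C[C@H](C=O)[C@@H](/C=C(\CO[Si](c2ccccc2)(c2ccccc2)C(C)(C)C)CCC=C)O1 | intermediate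
18 | (4R,5R)-5-[(1Z)-2-(TBDPSOCH2)hexa-1,5-dien-1-yl]-4-[(1S)-1-hydroxy-3-methylbut-3-en-1-yl]oxolan-2-one | O=C1C[C@H]([C@@H](O)CC(C)=C)[C@@H](/C=C(\CO[Si](c2ccccc2)(c2ccccc2)C(C)(C)C)CCC=C)O1 | intermediate
19 | (4S,5R)-5-[(1Z)-2-(TBDPSOCH2)hexa-1,5-dien-1-yl]-4-[(1S)-3-methyl-1-(TESO)but-3-en-1-yl]oxolan-2-one | O=C1C[C@H]([C@@H](O[Si](CC)(CC)CC)CC(C)=C)[C@@H](/C=C(\CO[Si](c2ccccc2)(c2ccccc2)C(C)(C)C)CCC=C)O1 | intermediate
20 | (3aS,4S,6Z,10Z,11aR)-10-(TBDPSOCH2)-6-methyl-4-(TESO)-3a,4,5,8,9,11a-hexahydrocyclodeca[b]furan-2(3H)-one | C1C(=O)O[C@@H]2/C=C(\CO[Si](c3ccccc3)(c3ccccc3)C(C)(C)C)CC/C=C(/C)C[C@H](O[Si](CC)(CC)CC)[C@@H]12 | intermediate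
21 | lithium enolate of 20 (C11=C12–OLi) | C1=C(O[Li])O[C@@H]2/C=C(\CO[Si](c3ccccc3)(c3ccccc3)C(C)(C)C)CC/C=C(/C)C[C@H](O[Si](CC)(CC)CC)[C@@H]12 | intermediate
22 | (3aS,4S,6Z,10Z,11aR)-10-(TBDPSOCH2)-3-[(dimethylamino)methyl]-6-methyl-4-(TESO)-3a,4,5,8,9,11a-hexahydrocyclodeca[b]furan-2(3H)-one (C3 epimers) | CN(C)CC1C(=O)O[C@@H]2/C=C(\CO[Si](c3ccccc3)(c3ccccc3)C(C)(C)C)CC/C=C(/C)C[C@H](O[Si](CC)(CC)CC)[C@@H]12 | intermediate
23 | trimethylammonium iodide of 22 | C[N+](C)(C)CC1C(=O)O[C@@H]2/C=C(\CO[Si](c3ccccc3)(c3ccccc3)C(C)(C)C)CC/C=C(/C)C[C@H](O[Si](CC)(CC)CC)[C@@H]12.[I-] | intermediate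
24 | (3aS,4S,6Z,10Z,11aR)-10-(TBDPSOCH2)-6-methyl-3-methylidene-4-(TESO)-3a,4,5,8,9,11a-hexahydrocyclodeca[b]furan-2(3H)-one | C=C1C(=O)O[C@@H]2/C=C(\CO[Si](c3ccccc3)(c3ccccc3)C(C)(C)C)CC/C=C(/C)C[C@H](O[Si](CC)(CC)CC)[C@@H]12 | intermediate
25 | (3aR,4S,6Z,10Z,11aR)-10-(TBDPSOCH2)-4-hydroxy-6-methyl-3-methylidene-3a,4,5,8,9,11a-hexahydrocyclodeca[b]furan-2(3H)-one | C=C1C(=O)O[C@@H]2/C=C(\CO[Si](c3ccccc3)(c3ccccc3)C(C)(C)C)CC/C=C(/C)C[C@H](O)[C@@H]12 | intermediate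
26 | methyl (2S)-3-hydroxy-2-methylpropanoate | COC(=O)[C@@H](C)CO | starting material
27 | methyl (2S)-3-(TBSO)-2-methylpropanoate | COC(=O)[C@@H](C)CO[Si](C)(C)C(C)(C)C | intermediate
28 | (2S)-3-(TBSO)-2-methylpropanoic acid | OC(=O)[C@@H](C)CO[Si](C)(C)C(C)(C)C | intermediate
29 | (3aR,4S,6Z,10Z,11aR)-10-(TBDPSOCH2)-6-methyl-3-methylidene-2-oxo-2,3,3a,4,5,8,9,11a-octahydrocyclodeca[b]furan-4-yl (2S)-3-(TBSO)-2-methylpropanoate | C=C1C(=O)O[C@@H]2/C=C(\CO[Si](c3ccccc3)(c3ccccc3)C(C)(C)C)CC/C=C(/C)C[C@H](OC(=O)[C@@H](C)CO[Si](C)(C)C(C)(C)C)[C@@H]12 | intermediate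
30 | (3aR,4S,6Z,10Z,11aR)-10-(hydroxymethyl)-6-methyl-3-methylidene-2-oxo-2,3,3a,4,5,8,9,11a-octahydrocyclodeca[b]furan-4-yl (2S)-3-hydroxy-2-methylpropanoate | C=C1C(=O)O[C@@H]2/C=C(\CO)CC/C=C(/C)C[C@H](OC(=O)[C@@H](C)CO)[C@@H]12 | target

**Step count and weak points**
Total: 19 steps. Longest linear sequence: 16 steps from prop-2-yn-1-ol (steps 1–5, 7–15, 18, 19).

Step 10 is at risk because aldehyde 17 is α‑branched and β‑acyloxy, so the addition may be slow, the catalyst may be mismatched with the substrate, and 17 may epimerise or eliminate. The fallback sets out from acid 15: it is converted to acid chloride 16 as in step 9 and coupled with tributyl(2-methylallyl)stannane under Pd(PPh3)4 catalysis (THF, rt, Stille acylation) to give the β,γ‑unsaturated ketone (4S,5R)-5-[(1Z)-2-(TBDPSOCH2)hexa-1,5-dien-1-yl]-4-(3-methylbut-3-enoyl)oxolan-2-one F1. C8 is then set by reagent‑controlled CBS reduction ((R)-Me-CBS oxazaborolidine, catecholborane, toluene, −78 °C), which returns to the route at 18.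

Step 12 is at risk because closing a ten‑membered ring with a trisubstituted olefin can give oligomers or an E/Z mixture. The fallback sets out from 19: the lactone is reduced with iBu2AlH (CH2Cl2, −78 → 0 °C) to the seco‑diol (3S,4R,5Z)-6-(TBDPSOCH2)-3-[(1S)-3-methyl-1-(TESO)but-3-en-1-yl]deca-5,9-diene-1,4-diol F2, which no longer carries the ring fusion. Ring‑closing metathesis with RuCl2(=CHPh)(PCy3)(H2IMes) (toluene, 1 mM, 60–80 °C) then gives the macrocyclic diol 2-[(1S,2R,3Z,7Z,10S)-4-(TBDPSOCH2)-2-hydroxy-8-methyl-10-(TESO)cyclodeca-3,7-dien-1-yl]ethan-1-ol F3. Oxidative lactonisation with TEMPO (cat.) and PhI(OAc)2 (CH2Cl2, rt) oxidises only the primary alcohol, and the lactol closes onto the free 6‑OH because O8 is still silylated; this returns to the route at 20.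

Step 13 is at risk because kinetic enolisation of the macrocyclic lactone with LiN(iPr)2 and the Mannich alkylation may be incomplete. The fallback sets out from 20: Claisen formylation (NaH, HCO2Et, THF, 0 °C → rt) gives the sodium enolate of the α‑formyl lactone, sodium [(3aS,4S,6Z,10Z,11aR)-10-(TBDPSOCH2)-6-methyl-2-oxo-4-(TESO)-3a,4,5,8,9,11a-hexahydrocyclodeca[b]furan-3(2H)-ylidene]methanolate F4. Heating F4 with paraformaldehyde (THF, 60 °C) brings about deformylative methylenation and returns to the route at 24, bypassing 22 and 23.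

**Further compounds**
F1 | step 10 | (4S,5R)-5-[(1Z)-2-(TBDPSOCH2)hexa-1,5-dien-1-yl]-4-(3-methylbut-3-enoyl)oxolan-2-one | O=C1C[C@H](C(=O)CC(C)=C)[C@@H](/C=C(\CO[Si](c2ccccc2)(c2ccccc2)C(C)(C)C)CCC=C)O1
F2 | step 12 | (3S,4R,5Z)-6-(TBDPSOCH2)-3-[(1S)-3-methyl-1-(TESO)but-3-en-1-yl]deca-5,9-diene-1,4-diol | OCC[C@H]([C@@H](O[Si](CC)(CC)CC)CC(C)=C)[C@H](O)/C=C(\CO[Si](c1ccccc1)(c1ccccc1)C(C)(C)C)CCC=C
F3 | step 12 | 2-[(1S,2R,3Z,7Z,10S)-4-(TBDPSOCH2)-2-hydroxy-8-methyl-10-(TESO)cyclodeca-3,7-dien-1-yl]ethan-1-ol | OCC[C@H]1[C@H](O)/C=C(\CO[Si](c2ccccc2)(c2ccccc2)C(C)(C)C)CC/C=C(/C)C[C@@H]1O[Si](CC)(CC)CC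
F4 | step 13 | sodium [(3aS,4S,6Z,10Z,11aR)-10-(TBDPSOCH2)-6-methyl-2-oxo-4-(TESO)-3a,4,5,8,9,11a-hexahydrocyclodeca[b]furan-3(2H)-ylidene]methanolate | [Na+].[O-]C=C1C(=O)O[C@@H]2/C=C(\CO[Si](c3ccccc3)(c3ccccc3)C(C)(C)C)CC/C=C(/C)C[C@H](O[Si](CC)(CC)CC)[C@@H]12
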